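**Retrosynthetic overview**
1. Last bonds: O8 desilylation, preceded by Yamaguchi esterification of the C9 hydroxyl with (2S,3S)-2,3-dimethyloxirane-2-carboxylic acid (Sharpless epoxidation of angelyl alcohol, then oxidation).
2. Ten-membered carbocycle (formed second): C2–C3 bond by intramolecular Nozaki–Hiyama–Kishi reaction of a Z-vinyl iodide with the C2 aldehyde, then oxidation to the Z-enone.
3. C7–C8 bond, C7 and C8 stereocentres and the α-methylene lactone: indium Barbier coupling of a 5-substituted 3-(bromomethyl)butenolide with a six-membered lactol carrying C9 (OPMB) and C10 (Me).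
4. Butenolide ring (formed first): (S)-2-vinyloxirane, acetylide opening, Negishi anti-carboalumination/iodination, 2-(bromomethyl)acrylate ester, ring-closing metathesis.
5. Lactol: Brown Z-crotylboration of crotonaldehyde, PMB ether, hydroboration, ozonolysis.

Assumption: (S)-2-vinyloxirane and (+)-Ipc2BOMe are bought as single enantiomers; labels C1–C15 are the germacranolide numbering of the target (C1 H2, C2 ketone, C3=C4(C15), C5 H2, C6 lactone carbinol, C7, C8 OH, C9 ester, C10(C14), C11=C13 H2, C12 lactone carbonyl). The route is a paper design; none of it has been run.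

**Fragment 1 (bromobutenolide)**

Step 1
Reactants: 1 (S)-2-vinyloxirane
Product: 2 (3R)-hex-1-en-5-yn-3-ol
Conditions: LiC≡CH·H2NCH2CH2NH2, DMSO, 0 °C to rt; H2O
Reagents that add atoms: lithium acetylide–ethylenediamine complex [Li+].[C-]#C.NCCN
Why: SN2 epoxide opening by the acetylide at the unsubstituted CH2 leaves the C–O stereocentre (future C6) untouched.

Step 2
Reactants: 2 (3R)-hex-1-en-5-yn-3-ol
Product: 5 (3R,5Z)-6-iodo-5-methylhexa-1,5-dien-3-ol, via E-alkenylalane 3 (not isolated), via Z-oxaaluminacycle 4 (not isolated)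
Conditions: Me3Al (3 equiv), Cp2ZrCl2 (0.25 equiv), (CH2Cl)2, rt then reflux; I2, THF, −30 to 0 °C
Reagents that add atoms: trimethylaluminium C[Al](C)C; iodine II
Why: Negishi zirconium-catalysed carboalumination adds Me–Al syn to the alkyne, the alkoxide-chelated alane isomerises on heating to the six-membered Z-metallacycle, and iodinolysis with retention gives the Z-iodide needed for the C3=C4 geometry.

Step 3
Reactants: 5 (3R,5Z)-6-iodo-5-methylhexa-1,5-dien-3-ol; 6 2-(bromomethyl)prop-2-enoic acid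
Product: 7 (3R,5Z)-6-iodo-5-methylhexa-1,5-dien-3-yl 2-(bromomethyl)prop-2-enoate
Conditions: DCC, DMAP (5 mol %), CH2Cl2, 0 °C
Reagents that add atoms: none
Why: Steglich esterification of the secondary allylic alcohol, with no stereocentre touched.

Step 4
Reactants: 7 (3R,5Z)-6-iodo-5-methylhexa-1,5-dien-3-yl 2-(bromomethyl)prop-2-enoate
Product: 8 (5R)-3-(bromomethyl)-5-[(2Z)-3-iodo-2-methylprop-2-en-1-yl]furan-2(5H)-one
Conditions: second-generation Grubbs catalyst (H2IMes)(PCy3)Cl2Ru=CHPh (5 mol %), CH2Cl2, 40 °C, 0.01 M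
Reagents that add atoms: none
Why: Ring-closing metathesis between the vinyl group and the acrylate closes the five-membered butenolide, while the trisubstituted vinyl iodide is inert.

**Fragment 2 (lactol)**

Step 5
Reactants: 9 (E)-but-2-enal
Product: 11 (3S,4S,5E)-3-methylhepta-1,5-dien-4-ol, via borinate ester 10 (not isolated)
Conditions: cis-2-butene, n-BuLi, KOtBu, THF, −78 to −45 °C; (+)-Ipc2BOMe [from (−)-α-pinene], −78 °C; BF3·OEt2; 9, −78 °C; NaOH, H2O2
Reagents that add atoms: cis-2-butene C/C=C\C, delivered as (Z)-but-2-enyl-diisopinocampheylborane C/C=C\CB([C@H]1C[C@H]2C[C@@H]([C@@H]1C)C2(C)C)[C@H]1C[C@H]2C[C@@H]([C@@H]1C)C2(C)C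
Why: Brown crotylboration through a Zimmerman–Traxler chair, in which the Z-crotyl geometry gives the syn OH/Me pair and the isopinocampheyl groups direct attack to the Re face of the aldehyde, sets C9 and C10.

Step 6
Reactants: 11 (3S,4S,5E)-3-methylhepta-1,5-dien-4-ol
Product: 12 1-methoxy-4-({[(3S,4S,5E)-3-methylhepta-1,5-dien-4-yl]oxy}methyl)benzene
Conditions: NaH, PMBCl, Bu4NI (cat.), DMF, 0 °C to rt
Reagents that add atoms: 4-methoxybenzyl chloride COc1ccc(CCl)cc1
Why: Williamson etherification puts a chelating, oxidatively removable group on O9.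

Step 7
Reactants: 12 1-methoxy-4-({[(3S,4S,5E)-3-methylhepta-1,5-dien-4-yl]oxy}methyl)benzene
Product: 14 (3S,4R,5E)-4-[(4-methoxybenzyl)oxy]-3-methylhept-5-en-1-ol, via B-alkyl-9-BBN adduct 13 (not isolated)
Conditions: 9-BBN, THF, 0 °C to rt; NaOH, H2O2
Reagents that add atoms: hydrogen peroxide OO
Why: Anti-Markovnikov hydroboration–oxidation in which 9-BBN takes only the terminal vinyl group and leaves the internal propenyl group.

Step 8
Reactants: 14 (3S,4R,5E)-4-[(4-methoxybenzyl)oxy]-3-methylhept-5-en-1-ol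
Product: 17 (3R,4S)-3-[(4-methoxybenzyl)oxy]-4-methyloxan-2-ol (anomers), via ozonide 15 (not isolated), via open hydroxy aldehyde 16 (not isolated)
Conditions: O3, CH2Cl2, −78 °C (stopped at first blue); PPh3, −78 °C to rt
Reagents that add atoms: ozone [O-][O+]=O
Why: Ozonolysis of the propenyl group unveils the C8 aldehyde, which closes onto the C2 hydroxyl as a six-membered lactol.

**Fragment 3 (epoxy acid)**

Step 9
Reactants: 18 methyl (Z)-2-methylbut-2-enoate (methyl angelate)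
Product: 19 (Z)-2-methylbut-2-en-1-ol
Conditions: iBu2AlH (2.2 equiv), CH2Cl2, −78 to 0 °C
Reagents that add atoms: none
Why: 1,2-Reduction of the enoate keeps the Z geometry.

Step 10
Reactants: 19 (Z)-2-methylbut-2-en-1-ol
Product: 20 [(2R,3S)-2,3-dimethyloxiran-2-yl]methanol
Conditions: Ti(OiPr)4 (10 mol %), D-(−)-DIPT (12 mol %), TBHP, 4 Å MS, CH2Cl2, −20 °C
Reagents that add atoms: tert-butyl hydroperoxide CC(C)(C)OO
Why: Katsuki–Sharpless asymmetric epoxidation, where D-(−)-tartrate selects the face giving the (2R,3S)-epoxy alcohol and the Z-alkene fixes the cis methyl/carbinol relationship.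

Step 11
Reactants: 20 [(2R,3S)-2,3-dimethyloxiran-2-yl]methanol
Product: 21 (2S,3S)-2,3-dimethyloxirane-2-carboxylic acid
Conditions: RuCl3·xH2O (2 mol %), NaIO4, CCl4/MeCN/H2O, rt
Reagents that add atoms: water O
Why: Sharpless RuO4 oxidation of the primary alcohol to the acid leaves the epoxide intact (C2 becomes S only through the priority change).

**Coupling and endgame**

Step 12
Reactants: 8 (5R)-3-(bromomethyl)-5-[(2Z)-3-iodo-2-methylprop-2-en-1-yl]furan-2(5H)-one; 17 (3R,4S)-3-[(4-methoxybenzyl)oxy]-4-methyloxan-2-ol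
Product: 23 (4R,5R)-4-{(1R,2R,3S)-1,5-dihydroxy-2-[(4-methoxybenzyl)oxy]-3-methylpentyl}-5-[(2Z)-3-iodo-2-methylprop-2-en-1-yl]-3-methylideneoxolan-2-one, via allylindium dibromide 22 (not isolated)
Conditions: In powder, THF/H2O (2:1), rt
Reagents that add atoms: none
Why: Barbier 2-(alkoxycarbonyl)allylation in which the allylindium adds at its γ-carbon (C7) anti to the C6 side chain (trans lactone), the ring-fixed E-type geometry in a closed chair places O8 and C11 syn along the backbone, and indium chelation to the C9 OPMB oxygen favours the same aldehyde face, so C7 and C8 are both R.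

Step 13
Reactants: 23 (the diol from step 12)
Product: 24 O2,O8-bis(triethylsilyl) ether of 23
Conditions: TESOTf (2.5 equiv), 2,6-lutidine, CH2Cl2, −78 °C
Reagents that add atoms: triethylsilyl trifluoromethanesulfonate CC[Si](CC)(CC)OS(=O)(=O)C(F)(F)F
Why: Silylation of both hydroxyls masks O8 until the last step under conditions too mild for translactonisation.

Step 14
Reactants: 24 O2,O8-bis(triethylsilyl) ether of 23
Product: 26 C2 aldehyde (O8-TES; O9-PMB seco-aldehyde), via alkoxysulfonium chloride 25 (not isolated)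
Conditions: (COCl)2, DMSO, CH2Cl2, −78 to −40 °C; Et3N, −78 to 0 °C
Reagents that add atoms: none
Why: Under Swern conditions a primary triethylsilyl ether is cleaved and oxidised in one pot, while the hindered secondary one survives.

Step 15
Reactants: 26 C2 aldehyde (O8-TES; O9-PMB seco-aldehyde)
Product: 27 macrocyclic C2 allylic alcohol (O8-TES; O9-PMB; both C2 epimers)
Conditions: CrCl2 (10 equiv), NiCl2 (2 mol %), degassed DMSO/THF, rt, 0.002 M, slow addition
Reagents that add atoms: none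
Why: Intramolecular Nozaki–Hiyama–Kishi reaction in which zerovalent nickel inserts into the carbon–iodine bond with retention of the Z geometry and the alkenylchromium adds to the aldehyde, closing the ten-membered ring.

Step 16
Reactants: 27 macrocyclic C2 allylic alcohol (O8-TES; O9-PMB; both C2 epimers)
Product: 28 macrocyclic Z-enone (O8-TES; O9-PMB)
Conditions: DMP, NaHCO3, CH2Cl2, 0 °C to rt
Reagents that add atoms: none
Why: Dess–Martin oxidation converges both C2 epimers on the Z-enone.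

Step 17
Reactants: 28 macrocyclic Z-enone (O8-TES; O9-PMB)
Product: 29 C9 alcohol (O8-TES)
Conditions: DDQ, CH2Cl2/pH 7 buffer, 0 °C to rt
Reagents that add atoms: none
Why: Oxidative PMB cleavage frees O9 alone.

Step 18
Reactants: 29 C9 alcohol (O8-TES); 21 (2S,3S)-2,3-dimethyloxirane-2-carboxylic acid
Product: 31 O8-triethylsilyl ether of the target, via mixed anhydride 30 (not isolated)
Conditions: 21, 2,4,6-Cl3C6H2COCl, Et3N, THF, rt; then 29, DMAP, toluene, rt to 40 °C
Reagents that add atoms: none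
Why: Yamaguchi esterification acylates the only free hydroxyl (O9) without touching the epoxide stereocentres.

Step 19
Reactants: 31 O8-triethylsilyl ether of the target
Product: 32 target, (3aR,4R,5R,6S,9Z,11aR)-4-hydroxy-6,10-dimethyl-3-methylidene-2,8-dioxo-2,3,3a,4,5,6,7,8,11,11a-decahydrocyclodeca[b]furan-5-yl (2S,3S)-2,3-dimethyloxirane-2-carboxylate
Conditions: HF·pyridine, pyridine, THF, 0 °C
Reagents that add atoms: none
Why: Buffered fluoride desilylation frees O8 without acyl migration or epoxide opening.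

**Compound list**
1 | (S)-2-vinyloxirane | C=C[C@H]1CO1 | starting material
2 | (3R)-hex-1-en-5-yn-3-ol | O[C@@H](C=C)CC#C | intermediate
3 | dimethylaluminium (3R,5E)-6-(dimethylalumanyl)-5-methylhexa-1,5-dien-3-olate (E-alkenylalane) | C=C[C@H](O[Al](C)C)C/C(C)=C/[Al](C)C | intermediate (not isolated)
4 | (6R)-6-ethenyl-2,4-dimethyl-5,6-dihydro-2H-1,2-oxaluminine (Z-oxaaluminacycle) | C=C[C@H]1C/C(C)=C\[Al](C)O1 | intermediate (not isolated)
5 | (3R,5Z)-6-iodo-5-methylhexa-1,5-dien-3-ol | O[C@@H](C=C)C/C(C)=C\I | intermediate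
6 | 2-(bromomethyl)prop-2-enoic acid | C=C(CBr)C(=O)O | starting material
7 | (3R,5Z)-6-iodo-5-methylhexa-1,5-dien-3-yl 2-(bromomethyl)prop-2-enoate | C=C(CBr)C(=O)O[C@@H](C=C)C/C(C)=C\I | intermediate
8 | (5R)-3-(bromomethyl)-5-[(2Z)-3-iodo-2-methylprop-2-en-1-yl]furan-2(5H)-one | BrCC1=C[C@@H](C/C(C)=C\I)OC1=O | intermediate
9 | (E)-but-2-enal | C/C=C/C=O | starting material
10 | O-diisopinocampheylboryl ether of 11 (borinate ester) | C=C[C@H](C)[C@H](/C=C/C)OB([C@H]1C[C@H]2C[C@@H]([C@@H]1C)C2(C)C)[C@H]1C[C@H]2C[C@@H]([C@@H]1C)C2(C)C | intermediate (not isolated)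
11 | (3S,4S,5E)-3-methylhepta-1,5-dien-4-ol | C=C[C@H](C)[C@@H](O)/C=C/C | intermediate
12 | 1-methoxy-4-({[(3S,4S,5E)-3-methylhepta-1,5-dien-4-yl]oxy}methyl)benzene | C=C[C@H](C)[C@@H](OCc1ccc(OC)cc1)/C=C/C | intermediate
13 | 9-{(3S,4R,5E)-4-[(4-methoxybenzyl)oxy]-3-methylhept-5-en-1-yl}-9-borabicyclo[3.3.1]nonane | B1(CC[C@H](C)[C@@H](OCc2ccc(OC)cc2)/C=C/C)C2CCCC1CCC2 | intermediate (not isolated)
14 | (3S,4R,5E)-4-[(4-methoxybenzyl)oxy]-3-methylhept-5-en-1-ol | OCC[C@H](C)[C@@H](OCc1ccc(OC)cc1)/C=C/C | intermediate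
15 | 1,2,4-trioxolane (ozonide) from the C5=C6 bond of 14 | OCC[C@H](C)[C@@H](OCc1ccc(OC)cc1)C1OOC(C)O1 | intermediate (not isolated)
16 | (2R,3S)-5-hydroxy-2-[(4-methoxybenzyl)oxy]-3-methylpentanal | OCC[C@H](C)[C@@H](OCc1ccc(OC)cc1)C=O | intermediate (not isolated)
17 | (3R,4S)-3-[(4-methoxybenzyl)oxy]-4-methyloxan-2-ol (anomers) | OC1OCC[C@H](C)[C@H]1OCc2ccc(OC)cc2 | intermediate
18 | methyl (Z)-2-methylbut-2-enoate | C/C=C(/C)C(=O)OC | starting material
19 | (Z)-2-methylbut-2-en-1-ol | C/C=C(/C)CO | intermediate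
20 | [(2R,3S)-2,3-dimethyloxiran-2-yl]methanol | OC[C@@]1(C)O[C@H]1C | intermediate
21 | (2S,3S)-2,3-dimethyloxirane-2-carboxylic acid | O=C(O)[C@@]1(C)O[C@H]1C | intermediate
22 | dibromo{[(5R)-5-[(2Z)-3-iodo-2-methylprop-2-en-1-yl]-2-oxo-2,5-dihydrofuran-3-yl]methyl}indium | Br[In](Br)CC1=C[C@@H](C/C(C)=C\I)OC1=O | intermediate (not isolated)
23 | (4R,5R)-4-{(1R,2R,3S)-1,5-dihydroxy-2-[(4-methoxybenzyl)oxy]-3-methylpentyl}-5-[(2Z)-3-iodo-2-methylprop-2-en-1-yl]-3-methylideneoxolan-2-one | C=C1C(=O)O[C@H](C/C(C)=C\I)[C@H]1[C@@H](O)[C@H](OCc2ccc(OC)cc2)[C@@H](C)CCO | intermediate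
24 | O2,O8-bis(triethylsilyl) ether of 23 | C=C1C(=O)O[C@H](C/C(C)=C\I)[C@H]1[C@@H](O[Si](CC)(CC)CC)[C@H](OCc2ccc(OC)cc2)[C@@H](C)CCO[Si](CC)(CC)CC | intermediate
25 | O2-dimethylsulfonium chloride of the O8-TES, O9-PMB seco-alcohol | C=C1C(=O)O[C@H](C/C(C)=C\I)[C@H]1[C@@H](O[Si](CC)(CC)CC)[C@H](OCc2ccc(OC)cc2)[C@@H](C)CCO[S+](C)C.[Cl-] | intermediate (not isolated)
26 | C2 aldehyde: O8-TES, O9-PMB seco-aldehyde with the Z-vinyl iodide | C=C1C(=O)O[C@H](C/C(C)=C\I)[C@H]1[C@@H](O[Si](CC)(CC)CC)[C@H](OCc2ccc(OC)cc2)[C@@H](C)CC=O | intermediate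
27 | macrocyclic C2 allylic alcohol, O8-TES, O9-PMB, both C2 epimers, C6–C10 as in the target | C=C1C(=O)O[C@@H]2C/C(C)=C\C(O)C[C@H](C)[C@@H](OCc3ccc(OC)cc3)[C@H](O[Si](CC)(CC)CC)[C@@H]12 | intermediate
28 | macrocyclic Z-enone, O8-TES, O9-PMB | C=C1C(=O)O[C@@H]2C/C(C)=C\C(=O)C[C@H](C)[C@@H](OCc3ccc(OC)cc3)[C@H](O[Si](CC)(CC)CC)[C@@H]12 | intermediate
29 | macrocyclic Z-enone with free C9 hydroxyl, O8-TES | C=C1C(=O)O[C@@H]2C/C(C)=C\C(=O)C[C@H](C)[C@@H](O)[C@H](O[Si](CC)(CC)CC)[C@@H]12 | intermediate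
30 | (2S,3S)-2,3-dimethyloxirane-2-carboxylic 2,4,6-trichlorobenzoic anhydride | O=C(OC(=O)c1c(Cl)cc(Cl)cc1Cl)[C@@]2(C)O[C@H]2C | intermediate (not isolated)
31 | O8-triethylsilyl ether of the target | C=C1C(=O)O[C@@H]2C/C(C)=C\C(=O)C[C@H](C)[C@@H](OC(=O)[C@@]3(C)O[C@H]3C)[C@H](O[Si](CC)(CC)CC)[C@@H]12 | intermediate
32 | (3aR,4R,5R,6S,9Z,11aR)-4-hydroxy-6,10-dimethyl-3-methylidene-2,8-dioxo-2,3,3a,4,5,6,7,8,11,11a-decahydrocyclodeca[b]furan-5-yl (2S,3S)-2,3-dimethyloxirane-2-carboxylate | C=C1C(=O)O[C@@H]2C/C(C)=C\C(=O)C[C@H](C)[C@@H](OC(=O)[C@@]3(C)O[C@H]3C)[C@H](O)[C@@H]12 | target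

**Totals**
Total step count: 19. Longest linear sequence: 12 steps (steps 1–4 then 12–19; the branch 5–8 then 12–19 is equally long).

**Three steps most likely to fail**

Step 12 (Barbier coupling). The allyl reagent fixes C7 and C8, but the required C8/C9 syn relationship is the chelation (anti-Felkin) product, and chelation to a PMB ether is weak in water, so the diastereomer ratio may be low. The fallback moves the coupling to an open-chain aldehyde held in a pre-formed chelate under anhydrous conditions. It sets out from 14: silylation (TESCl, imidazole) gives triethyl({(3S,4R,5E)-4-[(4-methoxybenzyl)oxy]-3-methylhept-5-en-1-yl}oxy)silane F1; ozonolysis (O3, then PPh3) gives (2R,3S)-2-[(4-methoxybenzyl)oxy]-3-methyl-5-[(triethylsilyl)oxy]pentanal F2; F2 is complexed with MgBr2·OEt2 (CH2Cl2, −78 °C) and treated with the allylzinc bromide made from 8 and Zn dust in THF, giving the O2-mono(triethylsilyl) ether of 23 F3; TESOTf/2,6-lutidine on the C8 hydroxyl then comes back to the route at 24.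

Step 15 (ten-membered ring closure). A strained ring, entropic cost and possible transfer of the alkenyl group to the α-methylene lactone can all divert the alkenylchromium. The fallback closes the ring at C3=C4 by metathesis instead of at C2–C3. It sets out from 1: opening with isopropenylmagnesium bromide (CuI 10 mol %, THF, −30 °C) gives (3R)-5-methylhexa-1,5-dien-3-ol F4; esterification with 6 (DCC, DMAP) gives (3R)-5-methylhexa-1,5-dien-3-yl 2-(bromomethyl)prop-2-enoate F5; ring-closing metathesis (second-generation Grubbs catalyst) gives (5R)-3-(bromomethyl)-5-(2-methylprop-2-en-1-yl)furan-2(5H)-one F6; indium coupling with 17 as in step 12 gives the methallyl analogue of 23 F7; TESOTf gives its O2,O8-bis(triethylsilyl) ether F8; Swern oxidation gives the C2 aldehyde F9; intermolecular Nozaki–Hiyama–Kishi vinylation with vinyl bromide (CrCl2, NiCl2 cat., DMF) gives the C2 vinyl carbinol F10 as both epimers; ring-closing metathesis of F10 (second-generation Hoveyda–Grubbs catalyst (H2IMes)Cl2Ru=CH(2-iPrO-C6H4), toluene, 80 °C, 0.001 M), expected to give the Z trisubstituted alkene in the lactone-bridged ring, comes back to the route at 27.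

Step 18 (esterification). The C9 hydroxyl in the ring is flanked by the silyloxy-bearing C8 and the methyl-bearing C10, and the acid is α-quaternary, so acylation may stall. The fallback esterifies before ring closure. It sets out from 24: DDQ (CH2Cl2/pH 7 buffer) gives the O9-deprotected bis-silyl ether F11; Yamaguchi esterification with 21 gives the open-chain C9 epoxy ester F12; Swern oxidation gives the C2 aldehyde F13; Nozaki–Hiyama–Kishi cyclisation (CrCl2, NiCl2 cat., DMSO/THF, 0.002 M) gives the macrocyclic C2 allylic alcohol carrying the ester F14; Dess–Martin oxidation comes back to the route at 31.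

**Further compounds**
F1 | step 12 | triethyl({(3S,4R,5E)-4-[(4-methoxybenzyl)oxy]-3-methylhept-5-en-1-yl}oxy)silane | CC[Si](CC)(CC)OCC[C@H](C)[C@@H](OCc1ccc(OC)cc1)/C=C/C
F2 | step 12 | (2R,3S)-2-[(4-methoxybenzyl)oxy]-3-methyl-5-[(triethylsilyl)oxy]pentanal | CC[Si](CC)(CC)OCC[C@H](C)[C@@H](OCc1ccc(OC)cc1)C=O
F3 | step 12 | O2-mono(triethylsilyl) ether of 23 | C=C1C(=O)O[C@H](C/C(C)=C\I)[C@H]1[C@@H](O)[C@H](OCc2ccc(OC)cc2)[C@@H](C)CCO[Si](CC)(CC)CC
F4 | step 15 | (3R)-5-methylhexa-1,5-dien-3-ol | O[C@@H](C=C)CC(C)=C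
F5 | step 15 | (3R)-5-methylhexa-1,5-dien-3-yl 2-(bromomethyl)prop-2-enoate | C=C(CBr)C(=O)O[C@@H](C=C)CC(C)=C
F6 | step 15 | (5R)-3-(bromomethyl)-5-(2-methylprop-2-en-1-yl)furan-2(5H)-one | BrCC1=C[C@@H](CC(C)=C)OC1=O
F7 | step 15 | (4R,5R)-4-{(1R,2R,3S)-1,5-dihydroxy-2-[(4-methoxybenzyl)oxy]-3-methylpentyl}-3-methylidene-5-(2-methylprop-2-en-1-yl)oxolan-2-one | C=C1C(=O)O[C@H](CC(C)=C)[C@H]1[C@@H](O)[C@H](OCc2ccc(OC)cc2)[C@@H](C)CCO
F8 | step 15 | O2,O8-bis(triethylsilyl) ether of F7 | C=C1C(=O)O[C@H](CC(C)=C)[C@H]1[C@@H](O[Si](CC)(CC)CC)[C@H](OCc2ccc(OC)cc2)[C@@H](C)CCO[Si](CC)(CC)CC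
F9 | step 15 | C2 aldehyde from F8 | C=C1C(=O)O[C@H](CC(C)=C)[C@H]1[C@@H](O[Si](CC)(CC)CC)[C@H](OCc2ccc(OC)cc2)[C@@H](C)CC=O
F10 | step 15 | C2 vinyl carbinol from F9 (both epimers) | C=C1C(=O)O[C@H](CC(C)=C)[C@H]1[C@@H](O[Si](CC)(CC)CC)[C@H](OCc2ccc(OC)cc2)[C@@H](C)CC(O)C=C
F11 | step 18 | O9-deprotected 24 (C9 alcohol, O2,O8-bis-TES) | C=C1C(=O)O[C@H](C/C(C)=C\I)[C@H]1[C@@H](O[Si](CC)(CC)CC)[C@H](O)[C@@H](C)CCO[Si](CC)(CC)CC
F12 | step 18 | C9 (2S,3S)-2,3-dimethyloxirane-2-carboxylate of F11 | C=C1C(=O)O[C@H](C/C(C)=C\I)[C@H]1[C@@H](O[Si](CC)(CC)CC)[C@H](OC(=O)[C@@]2(C)O[C@H]2C)[C@@H](C)CCO[Si](CC)(CC)CC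
F13 | step 18 | C2 aldehyde from F12 | C=C1C(=O)O[C@H](C/C(C)=C\I)[C@H]1[C@@H](O[Si](CC)(CC)CC)[C@H](OC(=O)[C@@]2(C)O[C@H]2C)[C@@H](C)CC=O
F14 | step 18 | macrocyclic C2 allylic alcohol with the C9 epoxy ester, O8-TES (both C2 epimers) | C=C1C(=O)O[C@@H]2C/C(C)=C\C(O)C[C@H](C)[C@@H](OC(=O)[C@@]3(C)O[C@H]3C)[C@H](O[Si](CC)(CC)CC)[C@@H]12
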